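The benzene ring (C1 side chain, C3 OH, C5 OMe, C6 OAc) is opened at the C1–C6 bond. The meta oxygens at C3 and C5 and the C2' oxygen of the side chain sit on alternate carbons of one chain, the mark of a tetraketide grown on (R)-3-hydroxyhexadecanoate, with C6 as the carboxyl-bearing carbon. One operation unmasks a 3,5,7-triketo ester from a silyl-protected diketo-dioxinone and folds it by aldol closure and dehydration into a regiodefined 6-alkylresorcylate. The ester at C6 is later exchanged for oxygen by Dakin oxidation, so the three ring oxygens stay differentiated throughout. The stereocentre comes from a keto ester hydrogenation.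

Key step: step 7

Remark: the three-carbon ketone partner has to be the 6-(2-oxopropyl)dioxinone, since a 6-acetyl dioxinone would leave the chain one carbon short; Meldrum's acid, tetradecanoyl chloride and 2,2,6-trimethyl-4H-1,3-dioxin-4-one are taken as commercial.

Step 1
Reactants: 1 Meldrum's acid (2,2-dimethyl-1,3-dioxane-4,6-dione); 2 tetradecanoyl chloride
Product: 4 methyl 3-oxohexadecanoate, via acyl Meldrum's acid 3 (not isolated)
Conditions: pyridine (2 equiv), CH2Cl2, 0 °C to rt; dilute HCl wash; crude 3 in MeOH, reflux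
Reagents that add atoms: methanol (CO)
Why: C-acylation of Meldrum's acid followed by methanolysis of the acyl derivative with loss of acetone and CO2 is the standard two-carbon homologation of an acid chloride to a β-keto ester.

Step 2
Reactants: 4 methyl 3-oxohexadecanoate
Product: 5 methyl (3R)-3-hydroxyhexadecanoate
Conditions: H2 (50 atm), RuCl2[(R)-BINAP] (0.2 mol %), MeOH, 50 °C
Reagents that add atoms: none
Why: Noyori asymmetric hydrogenation of a β-keto ester, in which the chelated substrate on the (R)-BINAP ruthenium dichloride catalyst takes up hydride on one carbonyl face and C3 is set as R, the sense established for simple 3-oxoalkanoates.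

Step 3
Reactants: 5 methyl (3R)-3-hydroxyhexadecanoate
Product: 6 methyl (3R)-3-(tert-butyldimethylsilyloxy)hexadecanoate
Conditions: TBSCl, imidazole, DMF, rt
Reagents that add atoms: tert-butyldimethylsilyl chloride (CC(C)(C)[Si](C)(C)Cl)
Why: Imidazole-promoted silylation of a secondary alcohol is routine and leaves the stereocentre untouched, and the silyl ether later keeps the side-chain oxygen from acting as a nucleophile or leaving group.

Step 4
Reactants: 6 methyl (3R)-3-(tert-butyldimethylsilyloxy)hexadecanoate
Product: 7 (3R)-3-(tert-butyldimethylsilyloxy)-N-methoxy-N-methylhexadecanamide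
Conditions: MeNH(OMe)·HCl, iPrMgCl, THF, −20 to 0 °C; aq NH4Cl
Reagents that add atoms: N,O-dimethylhydroxylamine hydrochloride (CNOC.Cl)
Why: Aminolysis of the ester by the chloromagnesium amide of N,O-dimethylhydroxylamine (direct Weinreb amide formation) is fast at low temperature, where neither the silyl ether nor the β-silyloxy unit is at risk.

Step 5
Reactants: 8 2,2,6-trimethyl-4H-1,3-dioxin-4-one
Product: 9 2,2-dimethyl-6-(2-oxopropyl)-4H-1,3-dioxin-4-one
Conditions: LiN(SiMe3)2, THF, −78 °C; AcCl (0.5 equiv), −78 °C; 1 M HCl quench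
Reagents that add atoms: acetyl chloride (CC(Cl)=O)
Why: γ-Deprotonation gives the lithium dienolate of the dioxinone, which is C-acylated at the 6-methyl carbon (vinylogous Claisen acylation); two dienolates are used per acid chloride because the product is the stronger acid.

Step 6
Reactants: 9 2,2-dimethyl-6-(2-oxopropyl)-4H-1,3-dioxin-4-one; 7 (3R)-3-(tert-butyldimethylsilyloxy)-N-methoxy-N-methylhexadecanamide
Product: 10 6-[(6R)-6-(tert-butyldimethylsilyloxy)-2,4-dioxononadecyl]-2,2-dimethyl-4H-1,3-dioxin-4-one
Conditions: LiN(iPr)2 (2.1 equiv per 9), THF, −78 °C; then 7 (0.5 equiv per 9), −78 to −40 °C; AcOH quench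
Reagents that add atoms: none
Why: Claisen-type acylation of the 1,3-dianion of 9 at its terminal carbon by the Weinreb amide, whose chelated tetrahedral intermediate prevents over-addition and keeps the diketone hidden from the base until the quench.

Step 7
Reactants: 10 6-[(6R)-6-(tert-butyldimethylsilyloxy)-2,4-dioxononadecyl]-2,2-dimethyl-4H-1,3-dioxin-4-one
Product: 14 methyl 2-[(2R)-2-(tert-butyldimethylsilyloxy)pentadecyl]-4,6-dihydroxybenzoate, via acylketene 11 (not isolated), via triketo ester 12 (not isolated), via aldol adduct 13 (not isolated)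
Conditions: MeOH (10 equiv), PhMe, 110 °C (sealed tube); cool; K2CO3, MeOH, rt; then AcOH, rt
Reagents that add atoms: methanol (CO)
Why: Heating 10 expels acetone in a retro-hetero-Diels–Alder reaction and excess methanol intercepts acylketene 11 as the enolised triketo ester 12 before the ketene can lactonise onto a chain enol. Carbonate then forms the C2 carbanion between the ester and the C3 ketone, which adds to the C7 ketone in a 6-(enolendo)-exo-trig aldol closure (adduct 13) that makes the ring bond C1–C6 of the target numbering, and β-elimination of water followed by enolisation, finished by the acetic acid quench, gives the benzene ring. The closest known reaction type is the biomimetic aldol aromatisation of 3,5,7-triketo esters set free from diketo-dioxinones, a standard resorcylate synthesis. No stereocentre is formed (the two sp3 ring centres of 13 vanish on aromatisation) and the R carbinol carbon of the side chain, which is not α to a carbonyl, cannot epimerise. The step needs C-aldol closure to beat Claisen closure onto the ester, O-cyclisation to pyrones and E1cB loss of the silyloxy group; the C7 ketone is a better electrophile than the ester, the weak base at room temperature keeps the chain as delocalised 1,3-dicarbonyl enolates in which C8 is not deprotonated to a useful extent, the silyl ether removes the side-chain oxygen as a nucleophile, and aromatisation makes the aldol pathway irreversible.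

Step 8
Reactants: 14 methyl 2-[(2R)-2-(tert-butyldimethylsilyloxy)pentadecyl]-4,6-dihydroxybenzoate
Product: 16 methyl 4-(benzyloxy)-2-[(2R)-2-(tert-butyldimethylsilyloxy)pentadecyl]-6-methoxybenzoate, via monobenzyl ether 15 (not isolated)
Conditions: BnBr (1.0 equiv), K2CO3, DMF, rt; then MeI (3 equiv), 45 °C
Reagents that add atoms: benzyl bromide (BrCc1ccccc1); iodomethane (CI)
Why: Williamson etherification in two stages, in which the more acidic 4-OH para to the ester is benzylated first while the 6-OH is held in a hydrogen bond to the ester carbonyl, and excess iodomethane at higher temperature then methylates that chelated phenol.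

Step 9
Reactants: 16 methyl 4-(benzyloxy)-2-[(2R)-2-(tert-butyldimethylsilyloxy)pentadecyl]-6-methoxybenzoate
Product: 17 {4-(benzyloxy)-2-[(2R)-2-(tert-butyldimethylsilyloxy)pentadecyl]-6-methoxyphenyl}methanol
Conditions: LiAlH4, THF, 0 °C to rt
Reagents that add atoms: none
Why: Hydride reduction of the benzoate with LiAlH4 should give the benzylic alcohol, while the silyl, benzyl and methyl ethers are inert to the reagent.

Step 10
Reactants: 17 {4-(benzyloxy)-2-[(2R)-2-(tert-butyldimethylsilyloxy)pentadecyl]-6-methoxyphenyl}methanol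
Product: 18 4-(benzyloxy)-2-[(2R)-2-(tert-butyldimethylsilyloxy)pentadecyl]-6-methoxybenzaldehyde
Conditions: MnO2 (activated, excess), CH2Cl2, rt
Reagents that add atoms: none
Why: Activated MnO2 oxidises benzylic alcohols to aldehydes under neutral conditions without over-oxidation, which suits this acid-sensitive electron-rich benzyl alcohol.

Step 11
Reactants: 18 4-(benzyloxy)-2-[(2R)-2-(tert-butyldimethylsilyloxy)pentadecyl]-6-methoxybenzaldehyde
Product: 21 4-(benzyloxy)-2-[(2R)-2-hydroxypentadecyl]-6-methoxyphenol, via aryl formate 19 (not isolated), via silyl phenol 20 (not isolated)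
Conditions: mCPBA, CH2Cl2, 0 °C to rt; Me2S; then HCl (1.25 M in MeOH), rt
Reagents that add atoms: 3-chloroperoxybenzoic acid (OOC(=O)c1cccc(Cl)c1)
Why: Dakin-type Baeyer–Villiger oxidation, in which the aryl group activated by the ortho-methoxy and para-benzyloxy donors migrates in preference to hydride to give formate 19, and acid methanolysis then removes the formyl group and the secondary silyl ether in the same flask while the benzyl and methyl ethers stay.

Step 12
Reactants: 21 4-(benzyloxy)-2-[(2R)-2-hydroxypentadecyl]-6-methoxyphenol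
Product: 22 (2R)-1-[2-(acetyloxy)-5-(benzyloxy)-3-methoxyphenyl]pentadecan-2-yl acetate
Conditions: Ac2O, pyridine, DMAP (catalytic), CH2Cl2, rt
Reagents that add atoms: acetic anhydride (CC(=O)OC(C)=O)
Why: DMAP-catalysed acylation esterifies both the hindered phenol and the secondary alcohol, with retention at the stereocentre because no bond to that carbon is broken.

Step 13
Reactants: 22 (2R)-1-[2-(acetyloxy)-5-(benzyloxy)-3-methoxyphenyl]pentadecan-2-yl acetate
Product: 23 (2R)-1-[2-(acetyloxy)-5-hydroxy-3-methoxyphenyl]pentadecan-2-yl acetate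
Conditions: H2 (1 atm), 10% Pd/C, EtOAc, rt
Reagents that add atoms: none
Why: Hydrogenolysis of the aryl benzyl ether over Pd/C is chemoselective, since the aryl and alkyl acetates, the methyl ether and the non-benzylic C–O bond of the side chain are not cleaved under neutral conditions, and the acetate on C6 cannot migrate to the para oxygen.

Compound list
1 | Meldrum's acid (2,2-dimethyl-1,3-dioxane-4,6-dione) | CC1(C)OC(=O)CC(=O)O1 | starting material
2 | tetradecanoyl chloride | CCCCCCCCCCCCCC(Cl)=O | starting material
3 | 5-(1-hydroxytetradecylidene)-2,2-dimethyl-1,3-dioxane-4,6-dione (acyl Meldrum's acid, enol form) | CCCCCCCCCCCCCC(O)=C1C(=O)OC(C)(C)OC1=O | intermediate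
4 | methyl 3-oxohexadecanoate | CCCCCCCCCCCCCC(=O)CC(=O)OC | intermediate
5 | methyl (3R)-3-hydroxyhexadecanoate | CCCCCCCCCCCCC[C@H](CC(=O)OC)O | intermediate
6 | methyl (3R)-3-(tert-butyldimethylsilyloxy)hexadecanoate | CCCCCCCCCCCCC[C@H](CC(=O)OC)O[Si](C)(C)C(C)(C)C | intermediate
7 | (3R)-3-(tert-butyldimethylsilyloxy)-N-methoxy-N-methylhexadecanamide | CCCCCCCCCCCCC[C@H](CC(=O)N(C)OC)O[Si](C)(C)C(C)(C)C | intermediate
8 | 2,2,6-trimethyl-4H-1,3-dioxin-4-one | CC1=CC(=O)OC(C)(C)O1 | starting material
9 | 2,2-dimethyl-6-(2-oxopropyl)-4H-1,3-dioxin-4-one | CC(=O)CC1=CC(=O)OC(C)(C)O1 | intermediate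
10 | 6-[(6R)-6-(tert-butyldimethylsilyloxy)-2,4-dioxononadecyl]-2,2-dimethyl-4H-1,3-dioxin-4-one | CCCCCCCCCCCCC[C@H](CC(=O)CC(=O)CC1=CC(=O)OC(C)(C)O1)O[Si](C)(C)C(C)(C)C | intermediate
11 | (9R)-9-(tert-butyldimethylsilyloxy)-3,5,7-trioxodocos-1-en-1-one (acylketene) | CCCCCCCCCCCCC[C@H](CC(=O)CC(=O)CC(=O)C=C=O)O[Si](C)(C)C(C)(C)C | intermediate
12 | methyl (9R)-9-(tert-butyldimethylsilyloxy)-3,5,7-trioxodocosanoate | CCCCCCCCCCCCC[C@H](CC(=O)CC(=O)CC(=O)CC(=O)OC)O[Si](C)(C)C(C)(C)C | intermediate
13 | methyl 2-[(2R)-2-(tert-butyldimethylsilyloxy)pentadecyl]-2-hydroxy-4,6-dioxocyclohexane-1-carboxylate (aldol adduct; mixture of ring epimers and enol tautomers, side-chain centre R) | CCCCCCCCCCCCC[C@H](CC1(O)CC(=O)CC(=O)C1C(=O)OC)O[Si](C)(C)C(C)(C)C | intermediate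
14 | methyl 2-[(2R)-2-(tert-butyldimethylsilyloxy)pentadecyl]-4,6-dihydroxybenzoate | CCCCCCCCCCCCC[C@H](Cc1cc(O)cc(O)c1C(=O)OC)O[Si](C)(C)C(C)(C)C | intermediate
15 | methyl 4-(benzyloxy)-2-[(2R)-2-(tert-butyldimethylsilyloxy)pentadecyl]-6-hydroxybenzoate | CCCCCCCCCCCCC[C@H](Cc1cc(OCc2ccccc2)cc(O)c1C(=O)OC)O[Si](C)(C)C(C)(C)C | intermediate
16 | methyl 4-(benzyloxy)-2-[(2R)-2-(tert-butyldimethylsilyloxy)pentadecyl]-6-methoxybenzoate | CCCCCCCCCCCCC[C@H](Cc1cc(OCc2ccccc2)cc(OC)c1C(=O)OC)O[Si](C)(C)C(C)(C)C | intermediate
17 | {4-(benzyloxy)-2-[(2R)-2-(tert-butyldimethylsilyloxy)pentadecyl]-6-methoxyphenyl}methanol | CCCCCCCCCCCCC[C@H](Cc1cc(OCc2ccccc2)cc(OC)c1CO)O[Si](C)(C)C(C)(C)C | intermediate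
18 | 4-(benzyloxy)-2-[(2R)-2-(tert-butyldimethylsilyloxy)pentadecyl]-6-methoxybenzaldehyde | CCCCCCCCCCCCC[C@H](Cc1cc(OCc2ccccc2)cc(OC)c1C=O)O[Si](C)(C)C(C)(C)C | intermediate
19 | 4-(benzyloxy)-2-[(2R)-2-(tert-butyldimethylsilyloxy)pentadecyl]-6-methoxyphenyl formate | CCCCCCCCCCCCC[C@H](Cc1cc(OCc2ccccc2)cc(OC)c1OC=O)O[Si](C)(C)C(C)(C)C | intermediate
20 | 4-(benzyloxy)-2-[(2R)-2-(tert-butyldimethylsilyloxy)pentadecyl]-6-methoxyphenol | CCCCCCCCCCCCC[C@H](Cc1cc(OCc2ccccc2)cc(OC)c1O)O[Si](C)(C)C(C)(C)C | intermediate
21 | 4-(benzyloxy)-2-[(2R)-2-hydroxypentadecyl]-6-methoxyphenol | CCCCCCCCCCCCC[C@H](Cc1cc(OCc2ccccc2)cc(OC)c1O)O | intermediate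
22 | (2R)-1-[2-(acetyloxy)-5-(benzyloxy)-3-methoxyphenyl]pentadecan-2-yl acetate | CCCCCCCCCCCCC[C@H](Cc1cc(OCc2ccccc2)cc(OC)c1OC(C)=O)OC(C)=O | intermediate
23 | (2R)-1-[2-(acetyloxy)-5-hydroxy-3-methoxyphenyl]pentadecan-2-yl acetate | CCCCCCCCCCCCC[C@H](Cc1cc(O)cc(OC)c1OC(C)=O)OC(C)=O | target

Total step count: 13.
Longest linear sequence: 12 steps (steps 1–4 and 6–13, from 1 and 2); step 5 is a one-step side branch from 8.

Steps most likely to fail

Step 7 (key step). In the open triketo ester, base-induced loss of the silyloxy group or closure through oxygen to a pyrone may outrun the C-aldol, or the sequence may stall before dehydration. The fallback sets out from 10 and comes back at 14. The ring is closed before the dioxinone is opened, so that neither an acylketene nor a free triketo ester is formed. Et3N in CH2Cl2 at rt should let C5 of the intact dioxinone, as its vinylogous enolate, add to the distal ketone of 10 and aromatise to the acetonide-protected resorcylate 7-hydroxy-2,2-dimethyl-5-[(2R)-2-(tert-butyldimethylsilyloxy)pentadecyl]-4H-1,3-benzodioxin-4-one F1. NaOMe in MeOH at rt should then open the benzodioxinone by transesterification, with loss of acetone, to give 14.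

Step 6. Proton transfer from the α-CH2 of the Weinreb amide to the dianion, followed by loss of the silyloxy group, may compete with C-acylation and leave conversion low. The fallback sets out from 6 and comes back at 10. The electrophile is changed from an amide to an aldehyde and the oxidation level is corrected afterwards. iBu2AlH in CH2Cl2 at −78 °C should reduce 6 to (3R)-3-(tert-butyldimethylsilyloxy)hexadecanal F2. Aldol addition of the same dianion of 9 (LiN(iPr)2, THF, −78 °C) should give 6-[(6R)-6-(tert-butyldimethylsilyloxy)-4-hydroxy-2-oxononadecyl]-2,2-dimethyl-4H-1,3-dioxin-4-one F3 as a mixture of epimers at the new carbinol. Dess–Martin periodinane (NaHCO3, CH2Cl2, rt) should oxidise it to 10.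

Step 11. Hydride instead of aryl migration in the peracid adduct, or oxidation of the electron-rich ring and of the freed phenol by surplus peracid, may erode the Dakin step. The fallback sets out from 14 and comes back at 20. The carboxyl carbon is removed and the C6 oxygen is brought in by phenol oxidation instead; after decarboxylation the two meta oxygens are equivalent by position, so either may carry the methyl group.
- MeI (1 equiv), K2CO3, acetone should methylate only the non-chelated 4-OH to give methyl 2-[(2R)-2-(tert-butyldimethylsilyloxy)pentadecyl]-6-hydroxy-4-methoxybenzoate F4.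
- KOH in aqueous EtOH at reflux, then acidification and warming, should hydrolyse and decarboxylate it to 3-methoxy-5-[(2R)-2-(tert-butyldimethylsilyloxy)pentadecyl]phenol F5.
- (KSO3)2NO in phosphate-buffered aqueous acetone should oxidise the position para to the hydroxyl and give 2-methoxy-6-[(2R)-2-(tert-butyldimethylsilyloxy)pentadecyl]cyclohexa-2,5-diene-1,4-dione F6.
- Na2S2O4 in EtOAc/water should reduce it to 2-methoxy-6-[(2R)-2-(tert-butyldimethylsilyloxy)pentadecyl]benzene-1,4-diol F7.
- BnBr (1 equiv), K2CO3, acetone under argon should benzylate the unhindered hydroxyl and give 20, which is desilylated with HCl in MeOH as in the second stage of step 11 to give 21.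

Further compounds
F1 | step 7 | 7-hydroxy-2,2-dimethyl-5-[(2R)-2-(tert-butyldimethylsilyloxy)pentadecyl]-4H-1,3-benzodioxin-4-one | CCCCCCCCCCCCC[C@H](Cc1cc(O)cc2OC(C)(C)OC(=O)c12)O[Si](C)(C)C(C)(C)C
F2 | step 6 | (3R)-3-(tert-butyldimethylsilyloxy)hexadecanal | CCCCCCCCCCCCC[C@H](CC=O)O[Si](C)(C)C(C)(C)C
F3 | step 6 | 6-[(6R)-6-(tert-butyldimethylsilyloxy)-4-hydroxy-2-oxononadecyl]-2,2-dimethyl-4H-1,3-dioxin-4-one | CCCCCCCCCCCCC[C@H](CC(O)CC(=O)CC1=CC(=O)OC(C)(C)O1)O[Si](C)(C)C(C)(C)C
F4 | step 11 | methyl 2-[(2R)-2-(tert-butyldimethylsilyloxy)pentadecyl]-6-hydroxy-4-methoxybenzoate | CCCCCCCCCCCCC[C@H](Cc1cc(OC)cc(O)c1C(=O)OC)O[Si](C)(C)C(C)(C)C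
F5 | step 11 | 3-methoxy-5-[(2R)-2-(tert-butyldimethylsilyloxy)pentadecyl]phenol | CCCCCCCCCCCCC[C@H](Cc1cc(O)cc(OC)c1)O[Si](C)(C)C(C)(C)C
F6 | step 11 | 2-methoxy-6-[(2R)-2-(tert-butyldimethylsilyloxy)pentadecyl]cyclohexa-2,5-diene-1,4-dione | CCCCCCCCCCCCC[C@H](CC1=CC(=O)C=C(OC)C1=O)O[Si](C)(C)C(C)(C)C
F7 | step 11 | 2-methoxy-6-[(2R)-2-(tert-butyldimethylsilyloxy)pentadecyl]benzene-1,4-diol | CCCCCCCCCCCCC[C@H](Cc1cc(O)cc(OC)c1O)O[Si](C)(C)C(C)(C)C
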